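The retrosynthesis removes the two MOM acetals, then cuts the ketone bond C6–C(=O), then O1–C2 and C3–C4 of the pyran together, and last C4a–C4 (formyl) and C8–CH2 (prenyl). This leaves 5-methoxyresorcinol.
The double pyran cut is possible because C4 is a single carbon on C4a, and C4a stands between C8a (which carries O1) and C5 (which carries the methoxy group). The benzopyran therefore hides a 6-methoxysalicylaldehyde.
In the forward direction the benzene ring is bought. MOM-directed lithiations place the prenyl group (C8) and the formyl carbon (future C4), the pyran (the only ring made) closes next, and a third lithiation joins C6 to the aroyl unit.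
C3, C2 and the two methyl groups come from (2-methylprop-1-enyl)boronic acid, and the aroyl unit comes from methyl 4-hydroxybenzoate.
The target has no stereocentre and no alkene with E/Z isomers (C3=C4 is cis within the ring), so no stereochemistry has to be controlled.

Key step: step 5

Remark on the chemistry: labels O1, C2 … C8a follow the chromene numbering of the target, while systematic names of the benzene intermediates carry their own locants. Compounds 7, 12 and 19 each hold one transient stereocentre, form as racemates and lose that centre in the same flask.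

Step 1
Reactants: 1 5-methoxyresorcinol (5-methoxybenzene-1,3-diol)
Product: 2 1-methoxy-3,5-bis(methoxymethoxy)benzene
Conditions: MOMCl (2.6 equiv), K2CO3 (4 equiv), acetone, 0 °C to reflux
Reagents that add atoms: chloromethyl methyl ether (MOMCl), COCCl
Why: Williamson-type O-alkylation, in which the hard oxocarbenium-like electrophile reacts at both phenolic oxygens rather than at carbon, and the two acetals then serve as directing groups for every later lithiation.

Step 2
Reactants: 2 1-methoxy-3,5-bis(methoxymethoxy)benzene; 3 prenyl bromide (1-bromo-3-methylbut-2-ene)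
Product: 5 5-methoxy-1,3-bis(methoxymethoxy)-2-(3-methylbut-2-enyl)benzene, via aryllithium 4 (not isolated)
Conditions: n-BuLi (1.1 equiv), THF, 0 °C to rt, 1 h; then 3 (1.3 equiv), −78 °C to rt
Reagents that add atoms: none
Why: Directed ortho-metalation followed by SN2 allylation, in which the hydrogen between the two MOM ethers is flanked by two chelating acetals that bind n-BuLi better than the methyl ether does, so lithiation should occur there, and the aryllithium attacks the unhindered primary carbon of 3.

Step 3
Reactants: 5 5-methoxy-1,3-bis(methoxymethoxy)-2-(3-methylbut-2-enyl)benzene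
Product: 8 6-methoxy-2,4-bis(methoxymethoxy)-3-(3-methylbut-2-enyl)benzaldehyde, via aryllithium 6 (not isolated), via lithium hemiaminal alkoxide 7 (not isolated)
Conditions: n-BuLi (1.15 equiv), THF, −20 to 0 °C, 1 h; DMF (3 equiv), −78 °C to rt; H2O
Reagents that add atoms: N,N-dimethylformamide (DMF), CN(C)C=O
Why: Second directed ortho-metalation with a DMF quench (Bouveault-type formylation), where the two remaining ring hydrogens are equivalent by symmetry so only one aldehyde can form, and each lies between OMe and OMOM, whose joint coordination should make ring lithiation faster than removal of a benzylic allylic proton of the prenyl group.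

Step 4
Reactants: 8 6-methoxy-2,4-bis(methoxymethoxy)-3-(3-methylbut-2-enyl)benzaldehyde
Product: 9 2-hydroxy-6-methoxy-4-(methoxymethoxy)-3-(3-methylbut-2-enyl)benzaldehyde
Conditions: p-TsOH·H2O (0.1 equiv), MeOH, 0 °C to rt, stopped as soon as 8 is consumed
Reagents that add atoms: none
Why: Acid-catalysed transacetalisation of a MOM ether, selective for the one ortho to a carbonyl group, because the acetal next to the formyl group is twisted out of the ring plane between formyl and prenyl and its cleavage is helped by the hydrogen bond from the emerging phenol to the formyl oxygen, whereas the remote acetal has neither aid and should survive a short exposure to dilute acid that is also too mild to protonate the prenyl alkene.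

Step 5
Reactants: 9 2-hydroxy-6-methoxy-4-(methoxymethoxy)-3-(3-methylbut-2-enyl)benzaldehyde; 10 (2-methylprop-1-enyl)boronic acid
Product: 14 5-methoxy-7-(methoxymethoxy)-2,2-dimethyl-8-(3-methylbut-2-enyl)-2H-chromene, via iminium boronate 11 (not isolated), via allylic amine 12 (not isolated), via ortho-quinone methide 13 (not isolated)
Conditions: 10 (2 equiv), Bn2NH (0.4 equiv), 1,4-dioxane, 90 °C, 24 h
Reagents that add atoms: none
Why: Dibenzylamine condenses with the formyl group of 9 while the neighbouring phenoxide binds boron, giving zwitterion 11, in which the 2-methylprop-1-enyl group migrates from tetracoordinate boron to the iminium carbon and forms C3–C4 (Petasis borono-Mannich reaction). The racemic allylic amine 12 should ionise readily at 90 °C because its benzylic carbon is supported by three ring oxygens in ortho, ortho and para positions, and loss of dibenzylamine returns the catalyst and leaves ortho-quinone methide 13, whose butenylidene group should point towards the carbonyl oxygen and away from the bulkier C5 methoxy group. The pyran closes by thermal oxa-6π electrocyclisation of the O=C8a–C4a=C4–C3=C2 array, which joins O1 to the dimethyl-bearing C2 and restores aromaticity, so the six-membered ring forms pericyclically and irreversibly and drains the reversible steps before it. The closest known reaction type is the amine-catalysed condensation of salicylaldehydes with alkenylboronic acids to 2H-chromenes. No stereocentre survives, since the amine-bearing carbon of 12 becomes sp2 C4 and C2 carries two identical methyl groups. The only selectivity needed is the choice of ring oxygen, and the substrate fixes it: the sole free hydroxyl is ortho to the formyl group, the other ortho position holds the methyl ether, and the para oxygen is capped as its MOM ether, which also keeps the amine from turning the aldehyde into an unreactive vinylogous carboxylate.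

Step 6
Reactants: 15 methyl 4-hydroxybenzoate
Product: 16 methyl 4-(methoxymethoxy)benzoate
Conditions: MOMCl (1.3 equiv), K2CO3 (2 equiv), acetone, 0 °C to reflux
Reagents that add atoms: chloromethyl methyl ether (MOMCl), COCCl
Why: Williamson-type O-alkylation of the phenol, under which the methyl ester is inert.

Step 7
Reactants: 16 methyl 4-(methoxymethoxy)benzoate
Product: 17 N-methoxy-4-(methoxymethoxy)-N-methylbenzamide
Conditions: MeNH(OMe)·HCl (1.5 equiv), i-PrMgCl (3 equiv), THF, −20 to 0 °C
Reagents that add atoms: N,O-dimethylhydroxylamine hydrochloride, CNOC.Cl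
Why: Weinreb amide formation by aminolysis of the ester with the magnesium amide generated in the flask, conditions to which the aryl acetal is inert.

Step 8
Reactants: 14 5-methoxy-7-(methoxymethoxy)-2,2-dimethyl-8-(3-methylbut-2-enyl)-2H-chromene; 17 N-methoxy-4-(methoxymethoxy)-N-methylbenzamide
Product: 20 [5-methoxy-7-(methoxymethoxy)-2,2-dimethyl-8-(3-methylbut-2-enyl)-2H-chromen-6-yl][4-(methoxymethoxy)phenyl]methanone, via 6-lithiochromene 18 (not isolated), via tetrahedral lithium adduct 19 (not isolated)
Conditions: n-BuLi (1.05 equiv), THF, −20 to 0 °C, 1 h; 17 (1.2 equiv), −78 °C to rt; H2O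
Reagents that add atoms: none
Why: Directed ortho-metalation followed by Weinreb ketone synthesis, in which C6–H is the only ring hydrogen and lies between OMe and OMOM so that both groups steer n-BuLi to it, and the chelated adduct 19 persists until the quench and so rules out a second addition.

Step 9
Reactants: 20 [5-methoxy-7-(methoxymethoxy)-2,2-dimethyl-8-(3-methylbut-2-enyl)-2H-chromen-6-yl][4-(methoxymethoxy)phenyl]methanone
Product: 21 vismiaphenone F, (4-hydroxyphenyl)[7-hydroxy-5-methoxy-2,2-dimethyl-8-(3-methylbut-2-enyl)-2H-chromen-6-yl]methanone
Conditions: 3 M aq. HCl, MeOH, rt to 40 °C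
Reagents that add atoms: none
Why: Acid-catalysed transacetalisation of both MOM ethers, the usual way to unmask prenylated 2-hydroxyaryl ketones, in which the freed 7-hydroxyl is at once held in a hydrogen bond to the ketone and should therefore be a poor nucleophile towards the neighbouring prenyl alkene.

Compound list
1 | 5-methoxyresorcinol (5-methoxybenzene-1,3-diol) | COc1cc(O)cc(O)c1 | starting material
2 | 1-methoxy-3,5-bis(methoxymethoxy)benzene | COCOc1cc(OC)cc(OCOC)c1 | intermediate
3 | prenyl bromide (1-bromo-3-methylbut-2-ene) | CC(C)=CCBr | starting material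
4 | [4-methoxy-2,6-bis(methoxymethoxy)phenyl]lithium | [Li]c1c(OCOC)cc(OC)cc1OCOC | intermediate
5 | 5-methoxy-1,3-bis(methoxymethoxy)-2-(3-methylbut-2-enyl)benzene | COCOc1cc(OC)cc(OCOC)c1CC=C(C)C | intermediate
6 | [6-methoxy-2,4-bis(methoxymethoxy)-3-(3-methylbut-2-enyl)phenyl]lithium | [Li]c1c(OC)cc(OCOC)c(CC=C(C)C)c1OCOC | intermediate
7 | lithium (dimethylamino)[6-methoxy-2,4-bis(methoxymethoxy)-3-(3-methylbut-2-enyl)phenyl]methanolate (racemic) | [Li]OC(N(C)C)c1c(OC)cc(OCOC)c(CC=C(C)C)c1OCOC | intermediate
8 | 6-methoxy-2,4-bis(methoxymethoxy)-3-(3-methylbut-2-enyl)benzaldehyde | COCOc1cc(OC)c(C=O)c(OCOC)c1CC=C(C)C | intermediate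
9 | 2-hydroxy-6-methoxy-4-(methoxymethoxy)-3-(3-methylbut-2-enyl)benzaldehyde | COCOc1cc(OC)c(C=O)c(O)c1CC=C(C)C | intermediate
10 | (2-methylprop-1-enyl)boronic acid | CC(C)=CB(O)O | starting material
11 | zwitterion of the N,N-dibenzyliminium ion of 9 whose phenoxide oxygen is bound to a dihydroxy(2-methylprop-1-enyl)borate | COCOc1cc(OC)c(C=[N+](Cc2ccccc2)Cc2ccccc2)c(O[B-](O)(O)C=C(C)C)c1CC=C(C)C | intermediate
12 | 2-[1-(dibenzylamino)-3-methylbut-2-enyl]-3-methoxy-5-(methoxymethoxy)-6-(3-methylbut-2-enyl)phenol (racemic) | COCOc1cc(OC)c(C(C=C(C)C)N(Cc2ccccc2)Cc2ccccc2)c(O)c1CC=C(C)C | intermediate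
13 | (6Z)-5-methoxy-3-(methoxymethoxy)-2-(3-methylbut-2-enyl)-6-(3-methylbut-2-enylidene)cyclohexa-2,4-dien-1-one | CC(C)=C/C=C1\C(=O)C(CC=C(C)C)=C(OCOC)C=C1OC | intermediate
14 | 5-methoxy-7-(methoxymethoxy)-2,2-dimethyl-8-(3-methylbut-2-enyl)-2H-chromene | COCOc1cc(OC)c2C=CC(C)(C)Oc2c1CC=C(C)C | intermediate
15 | methyl 4-hydroxybenzoate | COC(=O)c1ccc(O)cc1 | starting material
16 | methyl 4-(methoxymethoxy)benzoate | COCOc1ccc(cc1)C(=O)OC | intermediate
17 | N-methoxy-4-(methoxymethoxy)-N-methylbenzamide | COCOc1ccc(cc1)C(=O)N(C)OC | intermediate
18 | [5-methoxy-7-(methoxymethoxy)-2,2-dimethyl-8-(3-methylbut-2-enyl)-2H-chromen-6-yl]lithium | [Li]c1c(OC)c2C=CC(C)(C)Oc2c(CC=C(C)C)c1OCOC | intermediate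
19 | lithium [methoxy(methyl)amino][4-(methoxymethoxy)phenyl][5-methoxy-7-(methoxymethoxy)-2,2-dimethyl-8-(3-methylbut-2-enyl)-2H-chromen-6-yl]methanolate (racemic) | [Li]OC(N(C)OC)(c1ccc(OCOC)cc1)c1c(OC)c2C=CC(C)(C)Oc2c(CC=C(C)C)c1OCOC | intermediate
20 | [5-methoxy-7-(methoxymethoxy)-2,2-dimethyl-8-(3-methylbut-2-enyl)-2H-chromen-6-yl][4-(methoxymethoxy)phenyl]methanone | COCOc1ccc(cc1)C(=O)c1c(OC)c2C=CC(C)(C)Oc2c(CC=C(C)C)c1OCOC | intermediate
21 | vismiaphenone F, (4-hydroxyphenyl)[7-hydroxy-5-methoxy-2,2-dimethyl-8-(3-methylbut-2-enyl)-2H-chromen-6-yl]methanone | COc1c2c(c(CC=C(C)C)c(O)c1C(=O)c1ccc(O)cc1)OC(C)(C)C=C2 | target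

Total step count: 9.
Longest linear sequence: 7 (steps 1, 2, 3, 4, 5, 8, 9). Steps 6 and 7 build the amide in parallel.

Steps most likely to fail

1. Step 5.
- What may go wrong: the formyl group of 9 sits between two ortho oxygens and receives electron density from three donors. Iminium formation may therefore be slow, and protodeboronation of the alkenylboronic acid at 90 °C may use up the reagent before the alkenyl transfer occurs.
- Fallback: it sets out from 9 and replaces the boron nucleophile by a magnesium one at the aldehyde stage.
- 2-Methylprop-1-enylmagnesium bromide (2.5 equiv, THF, 0 °C; the first equivalent is taken by the phenol) should add to the formyl carbon. This gives 2-(1-hydroxy-3-methylbut-2-enyl)-3-methoxy-5-(methoxymethoxy)-6-(3-methylbut-2-enyl)phenol F1.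
- Warming this ortho-hydroxybenzyl alcohol in toluene should expel water, pass through the same quinone methide 13 and close to the chromene. The route is rejoined at 14.

2. Step 8.
- What may go wrong: attack of the doubly ortho-substituted aryllithium on the amide carbonyl may be sluggish. That leaves time for base-induced breakdown of the N-methoxy amide and for proton transfer from the benzylic allylic CH2 of the prenyl group.
- Fallback: it sets out from 14 and 17 and moves the coupling to a lower oxidation level with a smaller and more reactive electrophile.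
- Amide 17 is reduced with i-Bu2AlH (THF, −78 °C) to 4-(methoxymethoxy)benzaldehyde F2.
- The lithiated chromene 18 is added to it at −78 °C to give [5-methoxy-7-(methoxymethoxy)-2,2-dimethyl-8-(3-methylbut-2-enyl)-2H-chromen-6-yl][4-(methoxymethoxy)phenyl]methanol F3.
- Oxidation of this benzhydrol with Dess–Martin periodinane buffered with NaHCO3 in CH2Cl2 comes back to the route at 20.

3. Step 4.
- What may go wrong: the second MOM group may be lost before the first is fully cleaved, so the reaction cannot be stopped cleanly at the mono-ether stage.
- Fallback: it sets out from 8 and reverses the logic, telling the two oxygens apart by protection instead of deprotection.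
- Both acetals are removed (aq. HCl, MeOH, 40 °C) to give 2,4-dihydroxy-6-methoxy-3-(3-methylbut-2-enyl)benzaldehyde F4.
- One equivalent of MOMCl with K2CO3 in acetone should then alkylate only the hydroxyl para to the formyl group, because the ortho hydroxyl is held in a hydrogen bond to the carbonyl oxygen. The route is rejoined at 9.

Further compounds
F1 | step 5 | 2-(1-hydroxy-3-methylbut-2-enyl)-3-methoxy-5-(methoxymethoxy)-6-(3-methylbut-2-enyl)phenol (racemic) | COCOc1cc(OC)c(C(O)C=C(C)C)c(O)c1CC=C(C)C
F2 | step 8 | 4-(methoxymethoxy)benzaldehyde | COCOc1ccc(C=O)cc1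
F3 | step 8 | [5-methoxy-7-(methoxymethoxy)-2,2-dimethyl-8-(3-methylbut-2-enyl)-2H-chromen-6-yl][4-(methoxymethoxy)phenyl]methanol (racemic) | COCOc1ccc(cc1)C(O)c1c(OC)c2C=CC(C)(C)Oc2c(CC=C(C)C)c1OCOC
F4 | step 4 | 2,4-dihydroxy-6-methoxy-3-(3-methylbut-2-enyl)benzaldehyde | COc1cc(O)c(CC=C(C)C)c(O)c1C=O
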